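For the reading at 2.5 d I left this note for whoever took over the bench. Sunday's, Friday's and Thursday's flasks each held solid J stirred in solution with the enzyme G, and J gave the product Q and perhaps a trace of the other product E.

| setting | west | north-west | Sunday's | Friday's | Thursday's |
|---|---|---|---|---|---|
| J | 0.029 M | 0.054 M | 0.015 M | 0.030 M | 0.060 M |
| G | 6.8 µM | 6.8 µM | 6.8 µM | 6.8 µM | 6.8 µM |
| remark | run made earlier | run made earlier |  |  |  |
| time |  |  | 2.5 d | 2.5 d | 2.5 d |

| run | time / d | Q / % | E / % | J / % |
|---|---|---|---|---|
| west | 0.500 | 1.2 | 0 | 97.7 |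
| west | 1.04 | 3.7 | 0.4 | 94.8 |
| west | 1.67 | 6.0 | 0 | 92.0 |
| west | 2.08 | 7.0 | 0 | 89.8 |
| west | 2.50 | 8.7 | 0 | 87.9 |
| north-west | 0.208 | 1.0 | 0.5 | 99.5 |
| north-west | 0.625 | 0.9 | 0 | 99.0 |
| north-west | 1.25 | 3.1 | 0 | 97.0 |
| north-west | 1.67 | 2.9 | 0 | 95.4 |
| north-west | 2.50 | 4.3 | 0.4 | 94.0 |

(each reading ± 0.5 percentage points)

- J is a solid; its amount is given per volume of the solution
- the analysis behind the earlier runs scatters by 0.5 percentage points, standard deviation
- at the start none of J is in solution
- "hardly changes" means that all values lie within two and a half points (for a concentration: within two and a half percent of the largest)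

- share of Q in all that became Q or E for Sunday's, Friday's, Thursday's, in this order
- the shape of the row from first to last (falls all the way / falls, then rises / hardly changes / rises, then falls / rises all the way)

I distrusted the percentages, so I turned the last Q readings into concentrations: the west run gave 2.52 mM and the north-west run 2.32 mM, though north-west held nearly twice the J. Their mean, 2.42 mM, I called the output, the concentration of Q standing at 2.5 d with 6.8 µM of G while solid J is present. Sunday's charge of 0.015 M stood above the output, so I expected solid J to remain there, with Q at 16.1% of the charge in Sunday's, 8.07% in Friday's and 4.04% in Thursday's.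

My instruction was to add no J, since north-west's extra J had shown no more Q than west at 2.5 d. West's last E reading was 0%, with a scatter of 0.5 percentage points, against Q at 8.7%. Allowing west one scatter of E put the share of Q, the selectivity, at an estimated 94.6%, and with one output of Q for all three flasks and E taken to follow Q, I wrote the row flat.

The forecast gave 99%, 99% and 99%, hardly changes: “the selectivity should not change with loading”.

The flasks gave 96.5%, 96.5% and 96.5%, so the row hardly changes.

    L + G → Q + G, rate k1*[L]*[G]/(1 + ([L]/Km1) + ([Q]/Kp1)) (3.60 mM, 0.190 mM, k = 250 M⁻¹ s⁻¹)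
    J ⇌ L, rate k2*(cs2 - [L]) while solid is left; crystals form when [L] > cs2 (solubility = 5.70 mM, k = 3.00 × 10⁻⁶ s⁻¹)
    2 G → D (k = 4.20 M⁻¹ s⁻¹)
    Q → E (k = 3.00 × 10⁻⁷ s⁻¹)

Sunday's Q at 2.5 d came to 2.38 mM and Thursday's to 2.38 mM, each beside my output of 2.42 mM. In Sunday's, the half-life of Q by its turning into E was 27 d, longer than the 2.5 d of the run, and E stood at 0.568% beside Q at 15.9%. Thursday's, at the same time, held E at 0.142% beside Q at 3.97%.

The readings were generated by integration with constants of no real substance, noise included.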